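The synthesis rests on cutting the bond between the diarylmethine carbon C7 and the alkene carbon C6 of the heptenyl chain (C1 is the benzylic CH2 of the far phenol; ring A is the acylphloroglucinol ring, primed). C7 stands ortho to the free 2'-OH of ring A, so it is the exocyclic end of an ortho-quinone methide O2'=C2'–C3'=C7. One chiral-biphenol-catalysed three-component condensation lets a ring A acetophenone with only O2' free, 4-(methoxymethoxy)benzaldehyde and an (E)-alkenylboronate carrying C1–C6 with its (S)-carbinol build that quinone methide in the flask and transfer the alkenyl group to C7 enantioselectively. Claisen–Schmidt condensation and acid deprotection finish the chalcone.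

Key step: step 6

Remark on numbering: chain atoms are C1–C7 as defined above (C3 carbinol, C5=C6 alkene, C7 diarylmethine); ring A is C1' (acyl), C2' (OH), C3' (bears C7), C4' (OH), C5' (H), C6' (OMe). In systematic names the heptenyl group is numbered from its point of attachment, so C7 appears there as C1 (1R) and C3 as C5 (5S).

Assumption: the facial sense of the chiral phosphoric acid in step 2 is assigned by analogy with simpler substrates. Both antipodes of this catalyst are available, so the antipode is used if a pilot run on a model substrate shows the reverse sense. Both enantiomers of the dibromo-biphenol in step 6 are also available, and the one that furnishes the (7R) product, as judged by such a pilot run, is used.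

Remark on materials: compounds 1, 2, 4, 10 and 12 are taken as catalogue compounds.

Step 1
Reactants: 1 1-iodo-4-(methoxymethoxy)benzene; 2 prop-2-en-1-ol (allyl alcohol)
Product: 3 3-[4-(methoxymethoxy)phenyl]propanal
Conditions: Pd(OAc)2 (2 mol%), n-Bu4NCl, NaHCO3, DMF, 40 °C
Reagents that add atoms: none
Why: Heck arylation of allyl alcohol under Jeffery conditions, in which the arylpalladium adds to the terminal alkene carbon and β-hydride elimination toward the carbinol carbon gives an enol that tautomerises to the 3-arylpropanal, while the aryl MOM ether is inert to NaHCO3 in DMF.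

Step 2
Reactants: 3 3-[4-(methoxymethoxy)phenyl]propanal; 4 allenylboronic acid pinacol ester
Product: 6 (3S)-1-[4-(methoxymethoxy)phenyl]hex-5-yn-3-ol, via pinacol borate ester 5 (not isolated)
Conditions: (R)-3,3'-bis(2,4,6-triisopropylphenyl)-1,1'-binaphthyl-2,2'-diyl hydrogen phosphate (10 mol%), 4 Å MS, toluene, −20 °C; then aq. NaHCO3
Reagents that add atoms: none
Why: Chiral phosphoric acid-catalysed asymmetric propargylation (SE2' allenylboration through a six-membered chair transition state), in which the (R)-catalyst is expected to direct attack to the Re face of the aldehyde, which for this unbranched aliphatic aldehyde corresponds to the (S)-carbinol, and the O–B bond of 5 is cleaved on aqueous work-up.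

Step 3
Reactants: 6 (3S)-1-[4-(methoxymethoxy)phenyl]hex-5-yn-3-ol
Product: 7 tert-butyl({(3S)-1-[4-(methoxymethoxy)phenyl]hex-5-yn-3-yl}oxy)dimethylsilane
Conditions: TBSCl, imidazole, DMF, rt
Reagents that add atoms: tert-butyldimethylsilyl chloride (TBSCl), CC(C)(C)[Si](C)(C)Cl
Why: Standard imidazole-promoted silylation of a secondary alcohol, which touches neither the stereocentre nor the terminal alkyne C–H.

Step 4
Reactants: 7 tert-butyl({(3S)-1-[4-(methoxymethoxy)phenyl]hex-5-yn-3-yl}oxy)dimethylsilane
Product: 9 diethyl [(1E,4S)-4-{[tert-butyl(dimethyl)silyl]oxy}-6-[4-(methoxymethoxy)phenyl]hex-1-en-1-yl]boronate, via alkenylbis(isopinocampheyl)borane 8 (not isolated)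
Conditions: (−)-Ipc2BH (crystalline, prepared beforehand from (+)-α-pinene and BH3·SMe2), THF, −25 → 0 °C; then CH3CHO (excess), 0 → 40 °C; volatiles removed in vacuo
Reagents that add atoms: (−)-diisopinocampheylborane, B([C@@H]1C[C@@H]2C[C@H]([C@H]1C)C2(C)C)[C@@H]1C[C@@H]2C[C@H]([C@H]1C)C2(C)C; acetaldehyde, CC=O
Why: Hydroboration–dealkylation, in which the hindered dialkylborane adds syn and anti-Markovnikov to the terminal alkyne to give the (E)-alkenylborane 8 and acetaldehyde then expels both isopinocampheyl groups as α-pinene by β-hydride transfer, leaving the (E)-diethyl alkenylboronate with MOM and TBS ethers untouched.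

Step 5
Reactants: 10 1-(2,4-dihydroxy-6-methoxyphenyl)ethan-1-one
Product: 11 1-[2-hydroxy-6-methoxy-4-(methoxymethoxy)phenyl]ethan-1-one
Conditions: MOMCl (1.05 equiv), i-Pr2NEt, CH2Cl2, 0 °C → rt
Reagents that add atoms: chloromethyl methyl ether (MOMCl), COCCl
Why: Chemoselective O-alkylation (Williamson type) of the free and more acidic 4'-OH, while the 2'-OH is held in a hydrogen bond to the acetyl oxygen and stays free with one equivalent of MOMCl.

Step 6
Reactants: 11 1-[2-hydroxy-6-methoxy-4-(methoxymethoxy)phenyl]ethan-1-one; 12 4-(methoxymethoxy)benzaldehyde; 9 diethyl [(1E,4S)-4-{[tert-butyl(dimethyl)silyl]oxy}-6-[4-(methoxymethoxy)phenyl]hex-1-en-1-yl]boronate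
Product: 15 1-{2-hydroxy-3-[(1R,2E,5S)-5-{[tert-butyl(dimethyl)silyl]oxy}-1,7-bis[4-(methoxymethoxy)phenyl]hept-2-en-1-yl]-6-methoxy-4-(methoxymethoxy)phenyl}ethan-1-one, via cyclic alkenylboronate 13 (not isolated), via ortho-quinone methide 14 (not isolated)
Conditions: 3,3'-Br2-BINOL (20 mol%; enantiomer chosen for the C7 configuration of 15), 3 Å MS, PhCF3, 70 °C; then H2O
Reagents that add atoms: none
Why: Phenol 11 exchanges onto boronate 9, and the boron held at O2' activates aldehyde 12 for attack by the neighbouring ring carbon C3', an ortho-specific Friedel–Crafts hydroxyalkylation whose adduct is held as the cyclic boronate 13. Heterolysis of the benzylic C7–O bond, helped by the para-alkoxyphenyl group and the electron-rich ring A, gives ortho-quinone methide 14, and the alkenyl group then moves from the dibromo-BINOL-bound boron, coordinated to the quinone methide oxygen, to C7 through a closed six-membered transition state, which forms the C6–C7 bond with retention of the (E)-alkene and rearomatises ring A. The closest known reaction type is the chiral-biphenol-catalysed multicomponent condensation of phenols, aldehydes and alkenylboronates, a Petasis-like conjugate boronate addition to an ortho-quinone methide. No ring of the product is closed; the six-membered dioxaborin ring of 13 forms only by O–B exchange and is opened again in the same flask. The new stereocentre C7 is controlled by the catalyst, whose binaphthyl unit on boron is expected to shield one face of the exocyclic C3'=C7 bond, while the remote (S)-centre at C3 should exert no significant bias, so that the face leading to (7R) is chosen by the catalyst enantiomer. The step needs site selectivity for C3' over C5' and chemoselectivity for the quinone methide over the ketone: the first is secured because O2' is the only free hydroxyl and boron delivers the aldehyde ortho to it, the second because an acetyl group, unlike a chalcone enone, does not accept an alkenylboronate.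

Step 7
Reactants: 15 1-{2-hydroxy-3-[(1R,2E,5S)-5-{[tert-butyl(dimethyl)silyl]oxy}-1,7-bis[4-(methoxymethoxy)phenyl]hept-2-en-1-yl]-6-methoxy-4-(methoxymethoxy)phenyl}ethan-1-one; 12 4-(methoxymethoxy)benzaldehyde
Product: 16 (2E)-1-{2-hydroxy-3-[(1R,2E,5S)-5-{[tert-butyl(dimethyl)silyl]oxy}-1,7-bis[4-(methoxymethoxy)phenyl]hept-2-en-1-yl]-6-methoxy-4-(methoxymethoxy)phenyl}-3-[4-(methoxymethoxy)phenyl]prop-2-en-1-one
Conditions: KOH (50% aq.), EtOH, 0 °C → rt; then cold dilute HCl to pH 5
Reagents that add atoms: none
Why: Claisen–Schmidt condensation, in which the ketone enolate adds to the non-enolisable aldehyde and E1cB dehydration gives the thermodynamically favoured (E)-enone, while the 2'-phenoxide keeps the chalcone open in base and C7–H, the silyl ether and the MOM ethers are not affected by KOH at room temperature.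

Step 8
Reactants: 16 (2E)-1-{2-hydroxy-3-[(1R,2E,5S)-5-{[tert-butyl(dimethyl)silyl]oxy}-1,7-bis[4-(methoxymethoxy)phenyl]hept-2-en-1-yl]-6-methoxy-4-(methoxymethoxy)phenyl}-3-[4-(methoxymethoxy)phenyl]prop-2-en-1-one
Product: 17 Epicalyxin B, (2E)-1-{2,4-dihydroxy-3-[(1R,2E,5S)-5-hydroxy-1,7-bis(4-hydroxyphenyl)hept-2-en-1-yl]-6-methoxyphenyl}-3-(4-hydroxyphenyl)prop-2-en-1-one
Conditions: 3 M aq. HCl, MeOH–THF, rt → 40 °C, short exposure under N2
Reagents that add atoms: none
Why: Acid-catalysed acetal exchange with methanol should remove the four aryl MOM ethers as dimethoxymethane and methanolysis should cleave the secondary TBS ether in the same pot, without involving any stereocentre or alkene; chalcones with this ring A pattern (2'-OH, 6'-OMe, 3'-alkyl) are known to come through such conditions in the open form when exposure is kept short.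

Compound list
1 | 1-iodo-4-(methoxymethoxy)benzene | COCOc1ccc(I)cc1 | starting material
2 | prop-2-en-1-ol (allyl alcohol) | C=CCO | starting material
3 | 3-[4-(methoxymethoxy)phenyl]propanal | COCOc1ccc(CCC=O)cc1 | intermediate
4 | 4,4,5,5-tetramethyl-2-(propa-1,2-dien-1-yl)-1,3,2-dioxaborolane (allenylboronic acid pinacol ester) | C=C=CB1OC(C)(C)C(C)(C)O1 | starting material
5 | 2-({(3S)-1-[4-(methoxymethoxy)phenyl]hex-5-yn-3-yl}oxy)-4,4,5,5-tetramethyl-1,3,2-dioxaborolane | C#CC[C@@H](OB1OC(C)(C)C(C)(C)O1)CCc1ccc(OCOC)cc1 | intermediate (not isolated)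
6 | (3S)-1-[4-(methoxymethoxy)phenyl]hex-5-yn-3-ol | C#CC[C@@H](O)CCc1ccc(OCOC)cc1 | intermediate
7 | tert-butyl({(3S)-1-[4-(methoxymethoxy)phenyl]hex-5-yn-3-yl}oxy)dimethylsilane | C#CC[C@@H](O[Si](C)(C)C(C)(C)C)CCc1ccc(OCOC)cc1 | intermediate
8 | [(1E,4S)-4-{[tert-butyl(dimethyl)silyl]oxy}-6-[4-(methoxymethoxy)phenyl]hex-1-en-1-yl]bis(isopinocampheyl)borane | B([C@@H]1C[C@@H]2C[C@H]([C@H]1C)C2(C)C)([C@@H]1C[C@@H]2C[C@H]([C@H]1C)C2(C)C)/C=C/C[C@@H](O[Si](C)(C)C(C)(C)C)CCc1ccc(OCOC)cc1 | intermediate (not isolated)
9 | diethyl [(1E,4S)-4-{[tert-butyl(dimethyl)silyl]oxy}-6-[4-(methoxymethoxy)phenyl]hex-1-en-1-yl]boronate | CCOB(OCC)/C=C/C[C@@H](O[Si](C)(C)C(C)(C)C)CCc1ccc(OCOC)cc1 | intermediate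
10 | 1-(2,4-dihydroxy-6-methoxyphenyl)ethan-1-one | COc1cc(O)cc(O)c1C(C)=O | starting material
11 | 1-[2-hydroxy-6-methoxy-4-(methoxymethoxy)phenyl]ethan-1-one | COCOc1cc(O)c(C(C)=O)c(OC)c1 | intermediate
12 | 4-(methoxymethoxy)benzaldehyde | COCOc1ccc(C=O)cc1 | starting material
13 | 1-{2-[(1E,4S)-4-{[tert-butyl(dimethyl)silyl]oxy}-6-[4-(methoxymethoxy)phenyl]hex-1-en-1-yl]-7-methoxy-5-(methoxymethoxy)-4-[4-(methoxymethoxy)phenyl]-4H-1,3,2-benzodioxaborin-8-yl}ethan-1-one, both configurations at the benzylic ring carbon (erased in the next event) | COc1cc(OCOC)c2c(c1C(C)=O)OB(/C=C/C[C@@H](O[Si](C)(C)C(C)(C)C)CCc1ccc(OCOC)cc1)OC2c1ccc(OCOC)cc1 | intermediate (not isolated)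
14 | (6Z)-2-acetyl-3-methoxy-5-(methoxymethoxy)-6-{[4-(methoxymethoxy)phenyl]methylidene}cyclohexa-2,4-dien-1-one (aryl group on the carbonyl side, reacting as its boron complex) | O=C1C(C(C)=O)=C(OC)C=C(OCOC)/C1=C/c1ccc(OCOC)cc1 | intermediate (not isolated)
15 | 1-{2-hydroxy-3-[(1R,2E,5S)-5-{[tert-butyl(dimethyl)silyl]oxy}-1,7-bis[4-(methoxymethoxy)phenyl]hept-2-en-1-yl]-6-methoxy-4-(methoxymethoxy)phenyl}ethan-1-one | COc1cc(OCOC)c([C@H](/C=C/C[C@@H](O[Si](C)(C)C(C)(C)C)CCc2ccc(OCOC)cc2)c2ccc(OCOC)cc2)c(O)c1C(C)=O | intermediate
16 | (2E)-1-{2-hydroxy-3-[(1R,2E,5S)-5-{[tert-butyl(dimethyl)silyl]oxy}-1,7-bis[4-(methoxymethoxy)phenyl]hept-2-en-1-yl]-6-methoxy-4-(methoxymethoxy)phenyl}-3-[4-(methoxymethoxy)phenyl]prop-2-en-1-one | COc1cc(OCOC)c([C@H](/C=C/C[C@@H](O[Si](C)(C)C(C)(C)C)CCc2ccc(OCOC)cc2)c2ccc(OCOC)cc2)c(O)c1C(=O)/C=C/c1ccc(OCOC)cc1 | intermediate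
17 | Epicalyxin B, (2E)-1-{2,4-dihydroxy-3-[(1R,2E,5S)-5-hydroxy-1,7-bis(4-hydroxyphenyl)hept-2-en-1-yl]-6-methoxyphenyl}-3-(4-hydroxyphenyl)prop-2-en-1-one | COc1cc(O)c([C@H](/C=C/C[C@@H](O)CCc2ccc(O)cc2)c2ccc(O)cc2)c(O)c1C(=O)/C=C/c1ccc(O)cc1 | target

Total step count: 8. Longest linear sequence: 7 steps (steps 1, 2, 3, 4, 6, 7, 8); step 5 prepares the second fragment.

Steps most likely to fail

Step 6. The hydroxyalkylation at the hydrogen-bonded 2'-phenol may be slower than unproductive consumption of the boronate (protodeboronation, chelation of boron by the acetyl oxygen). Facial discrimination in the alkenyl transfer may also be incomplete, which would give the C7 epimer alongside. The fallback sets out from 11 and 12 and comes back to the route at 15; it separates the two bond formations. Deprotonation of 11 with EtMgBr (1 equiv, CH2Cl2–toluene, 0 °C) and addition of 12 should give, by magnesium-phenoxide-directed ortho-hydroxyalkylation at C3', the racemic ortho-hydroxybenzhydrol F1. Brief exposure to EtOH with catalytic pyridinium p-toluenesulfonate should convert it, through the same quinone methide, into the racemic benzhydryl ethyl ether F2, a storable quinone methide precursor. F2 and boronate 9 are then combined with 3,3'-Br2-BINOL (the enantiomer that gives the (7R) product) in toluene at 60 °C in the known two-component boronate addition to return 15. Should facial control still be incomplete, the C7 epimers are diastereomers and can be separated by chromatography at 15 or 16.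

Step 8. Acid-promoted oxa-Michael closure of the 2'-hydroxychalcone to the flavanone may compete with acetal cleavage. The fallback sets out from 15 and comes back at 17; it reverses the order of the last two operations so that the enone never meets hot acid. Treatment of 15 with HCl in MeOH should remove the three MOM ethers and the silyl ether to give the deprotected acetophenone F3. Classical Claisen–Schmidt condensation of F3 with unprotected 4-hydroxybenzaldehyde (O=Cc1ccc(O)cc1) in concentrated aqueous KOH/EtOH, where the chalcone is held open as its phenoxide, followed by cold acidification to pH 5, should give 17 directly.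

Step 2. Enantiofacial discrimination may be incomplete with an unbranched aliphatic aldehyde, and the wrong C3 configuration would be carried forward as a diastereomer after step 6. The fallback sets out from 3 and comes back at 7; it sets the carbinol centre by ketone hydrogenation instead of C–C bond formation. Roskamp homologation of 3 with ethyl diazoacetate (SnCl2 cat., CH2Cl2) should give the β-keto ester F4. Noyori hydrogenation with RuCl2[(S)-BINAP] (H2, EtOH) should give the (S)-β-hydroxy ester F5, the sense following the established rule for β-keto esters. Silylation (TBSCl, imidazole) should give the silyl ether F6, i-Bu2AlH at −78 °C the aldehyde F7, and Ohira–Bestmann alkynylation (dimethyl (1-diazo-2-oxopropyl)phosphonate, K2CO3, MeOH) returns alkyne 7.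

Further compounds
F1 | step 6 | 1-[2-hydroxy-3-{hydroxy[4-(methoxymethoxy)phenyl]methyl}-6-methoxy-4-(methoxymethoxy)phenyl]ethan-1-one (racemic) | COc1cc(OCOC)c(C(O)c2ccc(OCOC)cc2)c(O)c1C(C)=O
F2 | step 6 | 1-[3-{ethoxy[4-(methoxymethoxy)phenyl]methyl}-2-hydroxy-6-methoxy-4-(methoxymethoxy)phenyl]ethan-1-one (racemic) | COc1cc(OCOC)c(C(OCC)c2ccc(OCOC)cc2)c(O)c1C(C)=O
F3 | step 8 | 1-{2,4-dihydroxy-3-[(1R,2E,5S)-5-hydroxy-1,7-bis(4-hydroxyphenyl)hept-2-en-1-yl]-6-methoxyphenyl}ethan-1-one | COc1cc(O)c([C@H](/C=C/C[C@@H](O)CCc2ccc(O)cc2)c2ccc(O)cc2)c(O)c1C(C)=O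
F4 | step 2 | ethyl 5-[4-(methoxymethoxy)phenyl]-3-oxopentanoate | CCOC(=O)CC(=O)CCc1ccc(OCOC)cc1
F5 | step 2 | ethyl (3S)-3-hydroxy-5-[4-(methoxymethoxy)phenyl]pentanoate | CCOC(=O)C[C@@H](O)CCc1ccc(OCOC)cc1
F6 | step 2 | ethyl (3S)-3-{[tert-butyl(dimethyl)silyl]oxy}-5-[4-(methoxymethoxy)phenyl]pentanoate | CCOC(=O)C[C@@H](O[Si](C)(C)C(C)(C)C)CCc1ccc(OCOC)cc1
F7 | step 2 | (3S)-3-{[tert-butyl(dimethyl)silyl]oxy}-5-[4-(methoxymethoxy)phenyl]pentanal | O=CC[C@@H](O[Si](C)(C)C(C)(C)C)CCc1ccc(OCOC)cc1
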